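**Strategy.** Everything rests on disconnecting the C3–C4 bond of the γ-lactone, between the quaternary carbinol carbon C3 (α to C2=O) and C4, by an Ireland–Claisen rearrangement. The structure invites it: C2(=O)–C3–C4 plus the carbon that becomes C7' is the γ,δ-unsaturated acid array that an ester enolate Claisen delivers. The precursor is the ester of a racemic O-BOM 3-aryllactic acid with (S,E)-5-silyloxypent-3-en-2-ol. One operation forms C3–C4, sets C3 and C4 by chirality transfer through a chair, and, after acid, closes the lactone on C5. The propenyl group left on C4 is cut to the C7' aldehyde, where Felkin-controlled arylation sets the last centre.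

Key step: step 6

Remark on the chemistry: the α-stereocentre of the aryllactic acid part (4, 5, 6, 10) is erased when the enolate forms in step 6, so this part is carried racemic. Locants C2–C5 and C7' are those of the target lactone.

Step 1
Reactants: 1 1-(benzyloxy)-4-bromo-2-methoxybenzene; 2 methyl oxirane-2-carboxylate (racemic)
Product: 4 methyl 3-[4-(benzyloxy)-3-methoxyphenyl]-2-hydroxypropanoate (racemic), via arylmagnesium bromide 3 (not isolated)
Conditions: Mg, THF, rt; then CuI (10 mol%), 2, THF, −40 → −20 °C; aq. NH4Cl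
Reagents that add atoms: none
Why: Copper-catalysed SN2 opening of the glycidic ester by the aryl Grignard reagent should occur at the unsubstituted epoxide carbon faster than addition to the ester at low temperature (cuprate-type epoxide opening); the carbinol centre formed is racemic and is erased in step 6.

Step 2
Reactants: 4 methyl 3-[4-(benzyloxy)-3-methoxyphenyl]-2-hydroxypropanoate
Product: 5 methyl 2-[(benzyloxy)methoxy]-3-[4-(benzyloxy)-3-methoxyphenyl]propanoate (racemic)
Conditions: BOMCl, i-Pr2NEt, n-Bu4NI (cat.), CH2Cl2, 0 °C → rt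
Reagents that add atoms: benzyl chloromethyl ether, ClCOCc1ccccc1
Why: O-Alkylation of the secondary alcohol with the reactive α-chloro ether under amine base (acetal-type Williamson etherification) installs a base-stable, chelating and hydrogenolysable BOM ether without enolising the ester.

Step 3
Reactants: 5 methyl 2-[(benzyloxy)methoxy]-3-[4-(benzyloxy)-3-methoxyphenyl]propanoate
Product: 6 2-[(benzyloxy)methoxy]-3-[4-(benzyloxy)-3-methoxyphenyl]propanoic acid (racemic)
Conditions: LiOH·H2O, THF–MeOH–H2O, rt; then 1 M HCl to pH 3, 0 °C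
Reagents that add atoms: lithium hydroxide, [Li+].[OH-]
Why: Saponification (BAc2 ester hydrolysis) frees the acid while the BOM acetal and the aryl benzyl ether are inert to hydroxide, and the acetal survives brief cold acidification.

Step 4
Reactants: 7 (S)-but-3-en-2-ol; 8 (allyloxy)(tert-butyl)dimethylsilane
Product: 9 (2S,3E)-5-[(tert-butyldimethylsilyl)oxy]pent-3-en-2-ol
Conditions: Hoveyda–Grubbs II (3 mol%), 8 (3 equiv), CH2Cl2, 40 °C
Reagents that add atoms: none
Why: Olefin cross-metathesis of a secondary allylic alcohol with an excess of the unhindered allyl silyl ether should be E-selective and does not touch the carbinol centre, so the S configuration of 7 is carried into 9.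

Step 5
Reactants: 6 2-[(benzyloxy)methoxy]-3-[4-(benzyloxy)-3-methoxyphenyl]propanoic acid; 9 (2S,3E)-5-[(tert-butyldimethylsilyl)oxy]pent-3-en-2-ol
Product: 10 (2S,3E)-5-[(tert-butyldimethylsilyl)oxy]pent-3-en-2-yl 2-[(benzyloxy)methoxy]-3-[4-(benzyloxy)-3-methoxyphenyl]propanoate (both epimers at the acid α-carbon)
Conditions: DCC, DMAP (cat.), CH2Cl2, 0 °C → rt
Reagents that add atoms: none
Why: Steglich esterification (carbodiimide activation with DMAP acyl transfer) acylates the secondary allylic alcohol with retention at its carbinol carbon; both epimers at the acid α-carbon are acceptable.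

Step 6
Reactants: 10 (2S,3E)-5-[(tert-butyldimethylsilyl)oxy]pent-3-en-2-yl 2-[(benzyloxy)methoxy]-3-[4-(benzyloxy)-3-methoxyphenyl]propanoate
Product: 15 (3S,4S)-3-[(benzyloxy)methoxy]-3-[4-(benzyloxy)-3-methoxybenzyl]-4-[(E)-prop-1-en-1-yl]dihydrofuran-2(3H)-one, via silyl ketene acetal 11 (not isolated), via trimethylsilyl ester 12 (not isolated), via silyloxy acid 13 (not isolated), via hydroxy acid 14 (not isolated)
Conditions: LDA, THF, −78 °C; TMSCl, −78 °C → rt, then 45 °C; aq. NH4Cl; crude product: CSA (10 mol%), MeOH, rt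
Reagents that add atoms: none
Why: LDA deprotonates the α-alkoxy ester to a lithium enolate held by chelation between the enolate oxygen and the BOM oxygen, so silylation should give the (Z)-ketene acetal 11 (OBOM cis to OSiMe3), which rearranges on warming by a concerted [3,3]-sigmatropic shift to silyl ester 12 (glycolate Ireland–Claisen rearrangement; the closest known type is the rearrangement of allyl esters of O-alkyl lactic acids to acids with an α-alkoxy quaternary carbon). The rearrangement should pass through a chair in which the methyl group on the carbinol carbon of the allyl part and the CH2OTBS group of the E-olefin are equatorial and the OBOM group lies trans to the allylic oxygen; C3 is thus controlled by the enolate geometry, C4 by the olefin geometry, and the absolute sense of both by 1,3-chirality transfer from the S carbinol centre of 9, which is consumed as it becomes the E-propenyl group (product descriptors 3S,4S, the spatial arrangement of the target's 3S,4R, because propenyl ranks below C5). The rearrangement itself closes no ring; the lactone is closed afterwards, when acid in methanol removes the primary silyl ether and the freed C5 hydroxyl attacks the C2 carboxyl of 14 in a 5-exo-trig acyl substitution. The selectivities needed are Z over E enolisation and chair over boat, secured by the chelating α-oxygen and by the acyclic E-allyl unit with its equatorial methyl group. Both epimers of 10 converge because the α-stereocentre of the acid part is erased in the enolate, and the BOM acetal, aryl benzyl ethers and electron-rich arenes are inert to the base and to the mild acid.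

Step 7
Reactants: 15 (3S,4S)-3-[(benzyloxy)methoxy]-3-[4-(benzyloxy)-3-methoxybenzyl]-4-[(E)-prop-1-en-1-yl]dihydrofuran-2(3H)-one
Product: 17 (3S,4S)-3-[(benzyloxy)methoxy]-3-[4-(benzyloxy)-3-methoxybenzyl]-4-formyldihydrofuran-2(3H)-one, via vicinal diol 16 (not isolated)
Conditions: OsO4 (2 mol%), NaIO4, 2,6-lutidine, 1,4-dioxane–H2O (3:1), rt; used at once
Reagents that add atoms: osmium tetroxide, O=[Os](=O)(=O)=O; sodium periodate, [Na+].[O-]I(=O)(=O)=O
Why: Johnson–Lemieux oxidative cleavage (catalytic syn-dihydroxylation to diol 16, then periodate glycol cleavage) of the only olefin spares the electron-rich arenes and benzyl ethers that ozone could attack, and buffered conditions with immediate use of 17 keep the C4 centre intact.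

Step 8
Reactants: 17 (3S,4S)-3-[(benzyloxy)methoxy]-3-[4-(benzyloxy)-3-methoxybenzyl]-4-formyldihydrofuran-2(3H)-one; 1 1-(benzyloxy)-4-bromo-2-methoxybenzene
Product: 20 (3S,4R)-3-[(benzyloxy)methoxy]-3-[4-(benzyloxy)-3-methoxybenzyl]-4-{(R)-[4-(benzyloxy)-3-methoxyphenyl](hydroxy)methyl}dihydrofuran-2(3H)-one, via aryllithium 18 (not isolated), via aryltitanium triisopropoxide 19 (not isolated)
Conditions: 1, n-BuLi, THF, −78 °C; ClTi(Oi-Pr)3, −78 → −40 °C; then 17, −40 → 0 °C; aq. NH4Cl
Reagents that add atoms: none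
Why: Bromine–lithium exchange and transmetallation give a weakly basic, non-chelating aryltitanium reagent that adds to the aldehyde but not to the lactone (chemoselective organotitanium carbonyl addition), and Felkin–Anh control with the quaternary C3 as the large group anti to the incoming aryl should set C7' as R.

Step 9
Reactants: 20 (3S,4R)-3-[(benzyloxy)methoxy]-3-[4-(benzyloxy)-3-methoxybenzyl]-4-{(R)-[4-(benzyloxy)-3-methoxyphenyl](hydroxy)methyl}dihydrofuran-2(3H)-one
Product: 22 (3S,4R)-3-hydroxy-3-(4-hydroxy-3-methoxybenzyl)-4-[(R)-hydroxy(4-hydroxy-3-methoxyphenyl)methyl]dihydrofuran-2(3H)-one (CNP0352022.1), via formaldehyde hemiacetal 21 (not isolated)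
Conditions: H2 (1 atm), 10% Pd/C, EtOAc–EtOH (1:1), rt, stopped as soon as 20 and 21 are consumed
Reagents that add atoms: none
Why: Heterogeneous hydrogenolysis cleaves both aryl benzyl ethers and the benzylic C–O bond of the BOM group, whose hemiacetal 21 loses formaldehyde to free the tertiary alcohol, while neutral conditions, room temperature and a short reaction time are chosen because the benzylic C7'–OH bond is cleaved far more slowly than benzyl ethers.

**Compound list**

1 | 1-(benzyloxy)-4-bromo-2-methoxybenzene | COc1cc(Br)ccc1OCc1ccccc1 | starting material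
2 | methyl oxirane-2-carboxylate (racemic methyl glycidate) | COC(=O)C1CO1 | starting material
3 | [4-(benzyloxy)-3-methoxyphenyl]magnesium bromide | COc1cc([Mg]Br)ccc1OCc1ccccc1 | intermediate
4 | methyl 3-[4-(benzyloxy)-3-methoxyphenyl]-2-hydroxypropanoate (racemic) | COC(=O)C(O)Cc1ccc(OCc2ccccc2)c(OC)c1 | intermediate
5 | methyl 2-[(benzyloxy)methoxy]-3-[4-(benzyloxy)-3-methoxyphenyl]propanoate (racemic) | COC(=O)C(OCOCc1ccccc1)Cc1ccc(OCc2ccccc2)c(OC)c1 | intermediate
6 | 2-[(benzyloxy)methoxy]-3-[4-(benzyloxy)-3-methoxyphenyl]propanoic acid (racemic) | OC(=O)C(OCOCc1ccccc1)Cc1ccc(OCc2ccccc2)c(OC)c1 | intermediate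
7 | (S)-but-3-en-2-ol | C[C@H](O)C=C | starting material
8 | (allyloxy)(tert-butyl)dimethylsilane | C=CCO[Si](C)(C)C(C)(C)C | starting material
9 | (2S,3E)-5-[(tert-butyldimethylsilyl)oxy]pent-3-en-2-ol | C[C@H](O)/C=C/CO[Si](C)(C)C(C)(C)C | intermediate
10 | (2S,3E)-5-[(tert-butyldimethylsilyl)oxy]pent-3-en-2-yl 2-[(benzyloxy)methoxy]-3-[4-(benzyloxy)-3-methoxyphenyl]propanoate (both epimers at the acid α-carbon) | C[C@H](OC(=O)C(OCOCc1ccccc1)Cc1ccc(OCc2ccccc2)c(OC)c1)/C=C/CO[Si](C)(C)C(C)(C)C | intermediate
11 | (Z)-trimethylsilyl ketene acetal of 10 (OBOM cis to OSiMe3; (2S,3E)-allyl unit unchanged) | C[C@H](O/C(O[Si](C)(C)C)=C(/OCOCc1ccccc1)Cc1ccc(OCc2ccccc2)c(OC)c1)/C=C/CO[Si](C)(C)C(C)(C)C | intermediate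
12 | trimethylsilyl (2S,3S,4E)-2-[(benzyloxy)methoxy]-2-[4-(benzyloxy)-3-methoxybenzyl]-3-{[(tert-butyldimethylsilyl)oxy]methyl}hex-4-enoate | COc1cc(C[C@@]([C@H](CO[Si](C)(C)C(C)(C)C)/C=C/C)(OCOCc2ccccc2)C(=O)O[Si](C)(C)C)ccc1OCc1ccccc1 | intermediate
13 | (2S,3S,4E)-2-[(benzyloxy)methoxy]-2-[4-(benzyloxy)-3-methoxybenzyl]-3-{[(tert-butyldimethylsilyl)oxy]methyl}hex-4-enoic acid | COc1cc(C[C@@]([C@H](CO[Si](C)(C)C(C)(C)C)/C=C/C)(OCOCc2ccccc2)C(=O)O)ccc1OCc1ccccc1 | intermediate
14 | (2S,3S,4E)-2-[(benzyloxy)methoxy]-2-[4-(benzyloxy)-3-methoxybenzyl]-3-(hydroxymethyl)hex-4-enoic acid | COc1cc(C[C@@]([C@H](CO)/C=C/C)(OCOCc2ccccc2)C(=O)O)ccc1OCc1ccccc1 | intermediate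
15 | (3S,4S)-3-[(benzyloxy)methoxy]-3-[4-(benzyloxy)-3-methoxybenzyl]-4-[(E)-prop-1-en-1-yl]dihydrofuran-2(3H)-one | COc1cc(C[C@@]2(OCOCc3ccccc3)C(=O)OC[C@@H]2/C=C/C)ccc1OCc1ccccc1 | intermediate
16 | (3S,4R)-3-[(benzyloxy)methoxy]-3-[4-(benzyloxy)-3-methoxybenzyl]-4-(1,2-dihydroxypropyl)dihydrofuran-2(3H)-one (diastereomers at the two new carbinol carbons) | COc1cc(C[C@@]2(OCOCc3ccccc3)C(=O)OC[C@@H]2C(O)C(C)O)ccc1OCc1ccccc1 | intermediate
17 | (3S,4S)-3-[(benzyloxy)methoxy]-3-[4-(benzyloxy)-3-methoxybenzyl]-4-formyldihydrofuran-2(3H)-one | COc1cc(C[C@@]2(OCOCc3ccccc3)C(=O)OC[C@@H]2C=O)ccc1OCc1ccccc1 | intermediate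
18 | [4-(benzyloxy)-3-methoxyphenyl]lithium | COc1cc([Li])ccc1OCc1ccccc1 | intermediate
19 | [4-(benzyloxy)-3-methoxyphenyl]titanium triisopropoxide | COc1cc([Ti](OC(C)C)(OC(C)C)OC(C)C)ccc1OCc1ccccc1 | intermediate
20 | (3S,4R)-3-[(benzyloxy)methoxy]-3-[4-(benzyloxy)-3-methoxybenzyl]-4-{(R)-[4-(benzyloxy)-3-methoxyphenyl](hydroxy)methyl}dihydrofuran-2(3H)-one | COc1cc(C[C@@]2(OCOCc3ccccc3)C(=O)OC[C@@H]2[C@@H](O)c2ccc(OCc3ccccc3)c(OC)c2)ccc1OCc1ccccc1 | intermediate
21 | (3S,4R)-3-(hydroxymethoxy)-3-(4-hydroxy-3-methoxybenzyl)-4-[(R)-hydroxy(4-hydroxy-3-methoxyphenyl)methyl]dihydrofuran-2(3H)-one | COc1cc(C[C@@]2(OCO)C(=O)OC[C@@H]2[C@@H](O)c2ccc(O)c(OC)c2)ccc1O | intermediate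
22 | (3S,4R)-3-hydroxy-3-(4-hydroxy-3-methoxybenzyl)-4-[(R)-hydroxy(4-hydroxy-3-methoxyphenyl)methyl]dihydrofuran-2(3H)-one | COc1cc(C[C@@]2(O)C(=O)OC[C@@H]2[C@@H](O)c2ccc(O)c(OC)c2)ccc1O | target

Total step count: 9

Longest linear sequence: 8 steps (steps 1, 2, 3, 5, 6, 7, 8, 9; step 4 is the side branch)

**Steps most likely to fail**

Step 6 (key step). The hindered tertiary α-carbon may be deprotonated incompletely, chelation control of the enolisation may be lost (mixed ketene acetal geometry), or part of the material may pass through a boat transition state. Each would erode the C3/C4 diastereoselectivity. The fallback builds the two centres one after the other on a preformed lactone. It sets out from 9. A Johnson–Claisen rearrangement (triethyl orthoacetate, cat. propionic acid, 140 °C) should transfer the chirality through the same chair to ethyl (3S,4E)-3-{[(tert-butyldimethylsilyl)oxy]methyl}hex-4-enoate F1. Acid in methanol removes the silyl group and closes (4S)-4-[(E)-prop-1-en-1-yl]dihydrofuran-2(3H)-one F2. Enolate hydroxylation (LiHMDS, then 2-(phenylsulfonyl)-3-phenyloxaziridine, THF, −78 °C) should give mainly the trans isomer (3R,4S)-3-hydroxy-4-[(E)-prop-1-en-1-yl]dihydrofuran-2(3H)-one F3. This is protected (BOMCl, i-Pr2NEt) as (3R,4S)-3-[(benzyloxy)methoxy]-4-[(E)-prop-1-en-1-yl]dihydrofuran-2(3H)-one F4. Its lithium enolate (LDA, THF–DMPU, −78 °C) is alkylated with 1-(benzyloxy)-4-(bromomethyl)-2-methoxybenzene on the face anti to the propenyl group, which re-sets C3 and returns to the route at 15.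

Step 8. The addition to the α-branched aldehyde may show poor facial selectivity, through competition between the Felkin–Anh mode and chelate-type delivery by the BOM oxygens. Epimerisation or β-elimination of the β-acyloxy aldehyde is a second drain. The fallback sets C7' by a reagent instead of by the substrate. It sets out from 20 as its mixture with the C7' epimer. Oxidation with Dess–Martin periodinane (NaHCO3, CH2Cl2, 0 °C) gives the aryl ketone (3S,4S)-4-[4-(benzyloxy)-3-methoxybenzoyl]-3-[(benzyloxy)methoxy]-3-[4-(benzyloxy)-3-methoxybenzyl]dihydrofuran-2(3H)-one F5. Corey–Bakshi–Shibata reduction then returns to the route at 20 ((S)-Me-CBS, catecholborane, toluene, −40 °C, by the aryl-as-large-group model; the antipodal catalyst is at hand should the branched C4 side dominate).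

Step 9. Over-reduction may occur, that is hydrogenolysis of the electron-rich benzylic C7'–O bond while the hindered tertiary BOM ether is still being cleaved, or the BOM cleavage may stall. The fallback removes the benzyl groups before the carbinol exists. It sets out from 20, which is oxidised as in the fallback for step 8 to the protected aryl ketone F5. Hydrogenolysis (H2, Pd/C, EtOAc, rt) then gives (3S,4S)-3-hydroxy-4-(4-hydroxy-3-methoxybenzoyl)-3-(4-hydroxy-3-methoxybenzyl)dihydrofuran-2(3H)-one F6, in which no benzylic C–O single bond is at risk. A hydroxyl-directed Evans–Saksena reduction (Me4NBH(OAc)3, MeCN–AcOH, −30 °C) should then give the 7'R carbinol and returns to the route at 22. Hydride is expected to be delivered from the C3–O–B unit through a chair with the C3 benzyl group equatorial.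

Further compounds
F1 | step 6 | ethyl (3S,4E)-3-{[(tert-butyldimethylsilyl)oxy]methyl}hex-4-enoate | CCOC(=O)C[C@H](CO[Si](C)(C)C(C)(C)C)/C=C/C
F2 | step 6 | (4S)-4-[(E)-prop-1-en-1-yl]dihydrofuran-2(3H)-one | O=C1OC[C@@H](C1)/C=C/C
F3 | step 6 | (3R,4S)-3-hydroxy-4-[(E)-prop-1-en-1-yl]dihydrofuran-2(3H)-one | O[C@H]1C(=O)OC[C@@H]1/C=C/C
F4 | step 6 | (3R,4S)-3-[(benzyloxy)methoxy]-4-[(E)-prop-1-en-1-yl]dihydrofuran-2(3H)-one | c1ccccc1COCO[C@H]1C(=O)OC[C@@H]1/C=C/C
F5 | step 8 | (3S,4S)-4-[4-(benzyloxy)-3-methoxybenzoyl]-3-[(benzyloxy)methoxy]-3-[4-(benzyloxy)-3-methoxybenzyl]dihydrofuran-2(3H)-one | COc1cc(C[C@@]2(OCOCc3ccccc3)C(=O)OC[C@@H]2C(=O)c2ccc(OCc3ccccc3)c(OC)c2)ccc1OCc1ccccc1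
F6 | step 9 | (3S,4S)-3-hydroxy-4-(4-hydroxy-3-methoxybenzoyl)-3-(4-hydroxy-3-methoxybenzyl)dihydrofuran-2(3H)-one | COc1cc(C[C@@]2(O)C(=O)OC[C@@H]2C(=O)c2ccc(O)c(OC)c2)ccc1O
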